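Which species holds most of the charged Q after 30 h in green, violet and blue? You could hand that to an integrator, but two ratios read off the earlier runs will name a leader.

common to all: X 21 mM (held)

| charge | Q | temperature | remark | time |
|---|---|---|---|---|
| gamma | 0.050 M | 8 °C | run made earlier |  |
| eta | 0.20 M | 24 °C | run made earlier |  |
| green | 0.10 M | 0 °C |  | 30 h |
| violet | 0.10 M | 15 °C |  | 30 h |
| blue | 0.10 M | 30 °C |  | 30 h |

| run | time / h | J / % | L / % | Q / % |
|---|---|---|---|---|
| gamma | 5.00 | 2.6 | 29.3 | 66.9 |
| gamma | 10.0 | 6.8 | 32.5 | 59.6 |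
| gamma | 15.0 | 11.9 | 33.5 | 55.6 |
| gamma | 20.0 | 18.7 | 29.9 | 52.5 |
| gamma | 25.0 | 21.0 | 27.9 | 49.9 |
| gamma | 30.0 | 24.9 | 27.5 | 47.5 |
| gamma | 40.0 | 31.9 | 25.6 | 41.3 |
| eta | 1.50 | 2.9 | 22.6 | 75.3 |
| eta | 3.00 | 4.1 | 22.4 | 70.9 |
| eta | 5.00 | 12.1 | 22.9 | 67.6 |
| eta | 6.00 | 10.6 | 21.8 | 67.0 |
| eta | 8.00 | 16.6 | 21.5 | 61.4 |
| eta | 10.0 | 20.1 | 22.1 | 59.5 |
| eta | 12.0 | 25.0 | 21.2 | 52.8 |

(standard deviation of a reading: 1 percentage point)

* which of these there is most of at the end, counted by the Q in it, green (Q / L / J)
* which of these there is most of at the end, counted by the Q in it, violet (Q / L / J)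
* which of these there is most of at the end, counted by the Q in it, blue (Q / L / J)
* final amount of the leader among these, as a percentage of the Q charged, in green
* final amount of the leader among these, as a percentage of the Q charged, in violet
* final amount of the leader among these, as a percentage of the Q charged, in blue

- the analysis behind the earlier runs scatters by 1 percentage point, standard deviation
- at the start none of X is in solution

In gamma's last reading J, L and Q add up to 98.8%, so I let each J hold one Q. Now divide one rate by the other: if L and Q stay in step, dL/dt over dQ/dt is simply L/Q, and time drops out. Pooling the last two readings gives 0.598 in gamma and 0.386 in eta. Call this ratio the split ρ: L over Q with the gas held, read as a pre-equilibrium. In percent of the charge, Q = (100 − J)/(1 + ρ), so Q stays ahead of J until J reaches the line 100/(2 + ρ).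

But the two runs differ in charge as well as temperature. I assume that with the gas held the charge cancels from L/Q, and I draw ln ρ straight against temperature. That gives 0.745 for green, 0.494 for violet and 0.327 for blue. A second doubt: ρ may take time to arrive, since gamma's readings of L/Q rose from 0.438 to 0.603 by 15.0 h. Green is colder than gamma, and if the ratio arrives later there, green's Q may end above my figure.

The split says nothing about J itself. So take a second ratio, κ, the rate of J per L: 0.0288 /h in gamma and 0.0961 /h in eta, drawn on the same kind of line. J then closes on the charge with the constant κρ/(1 + ρ).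

I reckon green at J 18.3% and Q 46.8%, with J under its line of 36.4%. I reckon violet at J 38.4% against a line of 40.1%, which is a narrow margin, so I name Q at 41.3% with doubt. I reckon blue at J 67.3%, over its line of 43.0%.

The forecast, made from the same runs, names Q at 48% in green, Q at 44% in violet and J at 61% in blue, that last figure lower than mine, noting that “J grows steadily while L is nearly flat”.

The flasks give Q 50.7% in green, Q 43.3% in violet and J 66.2% in blue.

    Q + D ⇌ L (K = 40.0 /M, k = 7.40 × 10⁻⁴ /M/s, Ea = 63.0 kJ/mol, ΔH = −22.0 kJ/mol)
    D ⇌ G (K = 130, k = 3.20 × 10⁻⁵ /s, Ea = 97.0 kJ/mol, ΔH = −70.0 kJ/mol)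
    D + L → J (k = 2.00 × 10⁻⁴ /M/s, Ea = 54.0 kJ/mol)
    X ⇌ D, rate k4*(csat - [D]) (kL = 0.00750 /s)
    (constants at 0 °C)

At 15.0 h blue still had Q 45.2% ahead of J 41.0%, with J under blue's line. The neighbour with blue's charges at 5 °C reached J 20.3%. Its split, drawn from gamma and eta as before, is 0.649, which puts its line at 37.7%, above that J, and Q leads there with 48.9%.

All runs are calculated for substances that don't exist; the scatter is artificial.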